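**Retrosynthetic overview**
- Target 22 is traced back to the 5,8-bis(benzyloxy)flavanone 19. The C4 carbonyl distinguishes O5 from O8 by chelation: the O5 benzyl is removed and replaced by methyl, then the O8 benzyl is hydrogenolysed.
- The feature used: C4a and C8a are adjacent ring A carbons that carry C4 and O1, and ring A is symmetric about the C4a–C8a bond once O5 and O8 bear the same group. Both ring C bonds (O1–C8a and C4–C4a) are therefore cut back to the symmetric aryne 16 and a three-carbon β-oxy ester that already holds C2 as S.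
- Aryne precursor 12 comes from bromophenol 8, dibromide 5, and 2,3-dimethoxy-1,4-benzoquinone 1 plus benzyl bromide 3. Silyl ether 15 comes from hydroxy ester 14, made by Noyori hydrogenation of β-keto ester 13, which sets C2.
- Ring order: rings A and B are bought as arenes; ring C is the only ring formed, in step 9.

Key step: step 9

Assumption: the hydroxyl of 14 enters the annulation as its trimethylsilyl ether 15, because a free O–H would protonate the aryl anion before it can attack the ester; 2,3-dimethoxy-1,4-benzoquinone is taken as purchasable.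

**Step 1**
Reactants: 1 2,3-dimethoxy-1,4-benzoquinone
Product: 2 2,3-dimethoxybenzene-1,4-diol
Conditions: Na2S2O4, H2O/EtOAc, rt, under N2
Reagents that add atoms: none
Why: Dithionite reduction of a quinone to its hydroquinone is a clean two-electron transfer that leaves the methoxy groups untouched.

**Step 2**
Reactants: 2 2,3-dimethoxybenzene-1,4-diol; 3 benzyl bromide
Product: 4 1,4-bis(benzyloxy)-2,3-dimethoxybenzene
Conditions: BnBr (2.5 equiv), K2CO3, DMF, 60 °C, under N2
Reagents that add atoms: benzyl bromide (3), BrCc1ccccc1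
Why: Williamson etherification of both phenoxides, run under nitrogen so the electron-rich hydroquinone is alkylated before it can reoxidise.

**Step 3**
Reactants: 4 1,4-bis(benzyloxy)-2,3-dimethoxybenzene
Product: 5 1,4-bis(benzyloxy)-2,3-dibromo-5,6-dimethoxybenzene
Conditions: NBS (2.2 equiv), MeCN, 0 °C to rt, dark
Reagents that add atoms: N-bromosuccinimide, O=C1CCC(=O)N1Br
Why: Electrophilic aromatic bromination: each free position is ortho to a benzyloxy and para to a methoxy group, so both are brominated while the unactivated benzyl rings stay intact.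

**Step 4**
Reactants: 5 1,4-bis(benzyloxy)-2,3-dibromo-5,6-dimethoxybenzene
Product: 8 3,6-bis(benzyloxy)-2-bromo-4,5-dimethoxyphenol, via arylmagnesium chloride 6 (not isolated), via dimethyl arylboronate 7 (not isolated)
Conditions: i-PrMgCl·LiCl (1.1 equiv), THF, −15 °C; B(OMe)3, −15 °C to rt; then AcOH, 30% aq H2O2, 0 °C to rt
Reagents that add atoms: hydrogen peroxide, OO
Why: Bromine–magnesium exchange with the turbo-Grignard reagent should stop after one bromine, since arylmagnesium 6 is deactivated towards a second exchange and does not eliminate to an aryne at this temperature; borate trapping and peroxide oxidation (1,2-aryl shift from boron to oxygen) then turn the C–Mg bond into the phenol.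

**Step 5**
Reactants: 8 3,6-bis(benzyloxy)-2-bromo-4,5-dimethoxyphenol
Product: 9 [3,6-bis(benzyloxy)-2-bromo-4,5-dimethoxyphenoxy]trimethylsilane
Conditions: HMDS, THF, 70 °C; concentrate and use crude
Reagents that add atoms: hexamethyldisilazane, C[Si](C)(C)N[Si](C)(C)C
Why: O-silylation of the phenol with HMDS gives the aryl silyl ether needed for the retro-Brook shift, with ammonia as the only by-product.

**Step 6**
Reactants: 9 [3,6-bis(benzyloxy)-2-bromo-4,5-dimethoxyphenoxy]trimethylsilane
Product: 12 3,6-bis(benzyloxy)-4,5-dimethoxy-2-(trimethylsilyl)phenyl trifluoromethanesulfonate, via aryllithium 10 (not isolated), via lithium 2-silylphenoxide 11 (not isolated)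
Conditions: n-BuLi, THF, −78 °C; then Tf2O, −78 °C to rt
Reagents that add atoms: trifluoromethanesulfonic anhydride, O=S(=O)(OS(=O)(=O)C(F)(F)F)C(F)(F)F
Why: Bromine–lithium exchange at −78 °C outpaces benzylic deprotonation, aryllithium 10 undergoes the 1,3 O-to-C silyl shift (retro-Brook rearrangement) to phenoxide 11, and triflation gives the ortho-silylaryl triflate (Kobayashi-type aryne precursor).

**Step 7**
Reactants: 13 ethyl 3-(3,4-dimethoxyphenyl)-3-oxopropanoate
Product: 14 ethyl (3S)-3-(3,4-dimethoxyphenyl)-3-hydroxypropanoate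
Conditions: RuCl2[(R)-BINAP] (0.5 mol %), H2 (50 bar), EtOH, 50 °C
Reagents that add atoms: none
Why: Noyori asymmetric hydrogenation of a β-keto ester: the chelated substrate receives hydride on one carbonyl face under control of the (R)-BINAP ligand, which for aryl β-keto esters is expected to give the (S)-alcohol (the future C2), and ethanol matches the ester so transesterification is irrelevant.

**Step 8**
Reactants: 14 ethyl (3S)-3-(3,4-dimethoxyphenyl)-3-hydroxypropanoate
Product: 15 ethyl (3S)-3-(3,4-dimethoxyphenyl)-3-[(trimethylsilyl)oxy]propanoate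
Conditions: TMSCl, imidazole, CH2Cl2, 0 °C; filter, concentrate
Reagents that add atoms: chlorotrimethylsilane, C[Si](C)(C)Cl
Why: Standard O-silylation of a secondary alcohol removes the only O–H proton of the coupling partner and makes the oxygen a fluoride-releasable alkoxide without touching the stereocenter.

**Step 9**
Reactants: 12 3,6-bis(benzyloxy)-4,5-dimethoxy-2-(trimethylsilyl)phenyl trifluoromethanesulfonate; 15 ethyl (3S)-3-(3,4-dimethoxyphenyl)-3-[(trimethylsilyl)oxy]propanoate
Product: 19 (2S)-5,8-bis(benzyloxy)-2-(3,4-dimethoxyphenyl)-6,7-dimethoxychroman-4-one, via symmetric aryne 16 (not isolated), via cesium alkoxide 17 (not isolated), via arylcesium adduct 18 (not isolated)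
Conditions: anhydrous CsF (3 equiv), 18-crown-6 (0.2 equiv), THF, 40 °C; 12 (1.5 equiv) added slowly to 15
Reagents that add atoms: none
Why: Proposed new method: fluoride removes the trimethylsilyl group of 12 with loss of triflate to give aryne 16 and, in the same flask, converts silyl ether 15 into the proton-free alkoxide 17, which adds to the strained triple bond (O1–C8a) to give aryl anion 18 at the future C4a. Anion 18 attacks the ethyl ester carbonyl through a six-membered transition state (6-exo-trig acyl substitution) and expels ethoxide, forming C4–C4a and closing ring C. The closest known reaction types are the fluoride-induced annulation of arynes with salicylate esters to xanthones and the fluoride-promoted use of silyl ethers as alkoxide equivalents in O-arylation; new here is an aliphatic secondary β-oxido ester as the partner that delivers both O and acyl carbon. No stereocenter is formed: C2 comes from 14 and its C–O bond is never broken, so the S configuration should be retained. The step needs acyl capture to beat quenching of 18, which is secured by having no O–H in the flask, by THF in place of acetonitrile, and by the proximity of the ester; the ethoxide released is expected to be taken up as ethoxytrimethylsilane by silyl transfer from 15, which also shields the base-sensitive flavanone from retro-oxa-Michael opening. Regiochemistry does not arise because the two aryne carbons of 16 are equivalent.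

**Step 10**
Reactants: 19 (2S)-5,8-bis(benzyloxy)-2-(3,4-dimethoxyphenyl)-6,7-dimethoxychroman-4-one
Product: 20 (2S)-8-(benzyloxy)-2-(3,4-dimethoxyphenyl)-5-hydroxy-6,7-dimethoxychroman-4-one
Conditions: MgBr2·OEt2 (3 equiv), toluene/Et2O, 70 °C; dilute aqueous acid work-up
Reagents that add atoms: none
Why: Chelation-controlled debenzylation: magnesium bridges the C4 carbonyl and O5, so only the peri benzyl ether is activated for SN2 attack by bromide, while the C8 benzyl ether and all methyl ethers lack such a chelate.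

**Step 11**
Reactants: 20 (2S)-8-(benzyloxy)-2-(3,4-dimethoxyphenyl)-5-hydroxy-6,7-dimethoxychroman-4-one
Product: 21 (2S)-8-(benzyloxy)-2-(3,4-dimethoxyphenyl)-5,6,7-trimethoxychroman-4-one
Conditions: MeI (excess), Ag2O, DMF, rt, dark
Reagents that add atoms: iodomethane, CI
Why: Purdie-type O-methylation: Ag2O is a mild, weakly basic halide acceptor, so the chelated C5 phenol should be alkylated without the enolisation and retro-oxa-Michael opening that would racemise C2.

**Step 12**
Reactants: 21 (2S)-8-(benzyloxy)-2-(3,4-dimethoxyphenyl)-5,6,7-trimethoxychroman-4-one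
Product: 22 (2S)-2-(3,4-dimethoxyphenyl)-8-hydroxy-5,6,7-trimethoxychroman-4-one
Conditions: H2 (1 atm), 10% Pd/C, EtOAc, rt; stop at consumption of 21
Reagents that add atoms: none
Why: Hydrogenolysis of the aryl benzyl ether over Pd/C under neutral conditions is much faster than reduction of the C4 ketone or cleavage of the cyclic benzylic C2–O1 bond, so the C8 phenol is freed with C2 intact.

**Compound list**
1 | 2,3-dimethoxy-1,4-benzoquinone | COC1=C(OC)C(=O)C=CC1=O | starting material
2 | 2,3-dimethoxybenzene-1,4-diol | COc1c(O)ccc(O)c1OC | intermediate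
3 | benzyl bromide | BrCc1ccccc1 | starting material
4 | 1,4-bis(benzyloxy)-2,3-dimethoxybenzene | COc1c(OC)c(OCc2ccccc2)ccc1OCc1ccccc1 | intermediate
5 | 1,4-bis(benzyloxy)-2,3-dibromo-5,6-dimethoxybenzene | COc1c(OC)c(OCc2ccccc2)c(Br)c(Br)c1OCc1ccccc1 | intermediate
6 | [2,5-bis(benzyloxy)-6-bromo-3,4-dimethoxyphenyl]magnesium chloride | COc1c(OC)c(OCc2ccccc2)c(Br)c([Mg]Cl)c1OCc1ccccc1 | intermediate
7 | dimethyl [2,5-bis(benzyloxy)-6-bromo-3,4-dimethoxyphenyl]boronate | COB(OC)c1c(Br)c(OCc2ccccc2)c(OC)c(OC)c1OCc1ccccc1 | intermediate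
8 | 3,6-bis(benzyloxy)-2-bromo-4,5-dimethoxyphenol | COc1c(OC)c(OCc2ccccc2)c(Br)c(O)c1OCc1ccccc1 | intermediate
9 | [3,6-bis(benzyloxy)-2-bromo-4,5-dimethoxyphenoxy]trimethylsilane | COc1c(OC)c(OCc2ccccc2)c(Br)c(O[Si](C)(C)C)c1OCc1ccccc1 | intermediate
10 | [3,6-bis(benzyloxy)-4,5-dimethoxy-2-(trimethylsilyloxy)phenyl]lithium | COc1c(OC)c(OCc2ccccc2)c([Li])c(O[Si](C)(C)C)c1OCc1ccccc1 | intermediate
11 | lithium 3,6-bis(benzyloxy)-4,5-dimethoxy-2-(trimethylsilyl)phenoxide | COc1c(OC)c(OCc2ccccc2)c([Si](C)(C)C)c([O-])c1OCc1ccccc1.[Li+] | intermediate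
12 | 3,6-bis(benzyloxy)-4,5-dimethoxy-2-(trimethylsilyl)phenyl trifluoromethanesulfonate | COc1c(OC)c(OCc2ccccc2)c([Si](C)(C)C)c(OS(=O)(=O)C(F)(F)F)c1OCc1ccccc1 | intermediate
13 | ethyl 3-(3,4-dimethoxyphenyl)-3-oxopropanoate | CCOC(=O)CC(=O)c1ccc(OC)c(OC)c1 | starting material
14 | ethyl (3S)-3-(3,4-dimethoxyphenyl)-3-hydroxypropanoate | COc1ccc([C@@H](O)CC(=O)OCC)cc1OC | intermediate
15 | ethyl (3S)-3-(3,4-dimethoxyphenyl)-3-[(trimethylsilyl)oxy]propanoate | COc1ccc([C@@H](O[Si](C)(C)C)CC(=O)OCC)cc1OC | intermediate
16 | 3,6-bis(benzyloxy)-4,5-dimethoxybenzyne | COC1=C(OCc2ccccc2)C#CC(OCc2ccccc2)=C1OC | intermediate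
17 | cesium (1S)-1-(3,4-dimethoxyphenyl)-3-ethoxy-3-oxopropan-1-olate | COc1ccc([C@@H]([O-])CC(=O)OCC)cc1OC.[Cs+] | intermediate
18 | ethyl (3S)-3-[3,6-bis(benzyloxy)-2-cesio-4,5-dimethoxyphenoxy]-3-(3,4-dimethoxyphenyl)propanoate | COc1ccc([C@@H](Oc2c([Cs])c(OCc3ccccc3)c(OC)c(OC)c2OCc2ccccc2)CC(=O)OCC)cc1OC | intermediate
19 | (2S)-5,8-bis(benzyloxy)-2-(3,4-dimethoxyphenyl)-6,7-dimethoxychroman-4-one | COc1ccc([C@@H]2CC(=O)c3c(OCc4ccccc4)c(OC)c(OC)c(OCc4ccccc4)c3O2)cc1OC | intermediate
20 | (2S)-8-(benzyloxy)-2-(3,4-dimethoxyphenyl)-5-hydroxy-6,7-dimethoxychroman-4-one | COc1ccc([C@@H]2CC(=O)c3c(O)c(OC)c(OC)c(OCc4ccccc4)c3O2)cc1OC | intermediate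
21 | (2S)-8-(benzyloxy)-2-(3,4-dimethoxyphenyl)-5,6,7-trimethoxychroman-4-one | COc1ccc([C@@H]2CC(=O)c3c(OC)c(OC)c(OC)c(OCc4ccccc4)c3O2)cc1OC | intermediate
22 | (2S)-2-(3,4-dimethoxyphenyl)-8-hydroxy-5,6,7-trimethoxychroman-4-one | COc1ccc([C@@H]2CC(=O)c3c(c(O)c(OC)c(OC)c3OC)O2)cc1OC | target

**Step count**
Total: 12 steps. Longest linear sequence: 10 steps (steps 1–6, then 9–12).

**Steps most likely to fail**

1. Step 9 (proposed new method). Aryl anion 18 may be quenched by proton transfer or by deprotonating the ester α-CH2 before acyl capture, which would give the uncyclised aryl ether or elimination. The aryne may also insert into the O–Si bond of unactivated 15, and ethoxide or fluoride may open 19 by retro-oxa-Michael reaction and erode the configuration at C2. The fallback uses known chemistry, sets out from bromophenol 8 and returns at 19.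
   - MOMCl and i-Pr2NEt in CH2Cl2 should give 1,4-bis(benzyloxy)-2-bromo-5,6-dimethoxy-3-(methoxymethoxy)benzene F1.
   - Bromine–lithium exchange (n-BuLi, THF, −78 °C) and acylation with N-methoxy-N-methylacetamide should give 1-[3,6-bis(benzyloxy)-4,5-dimethoxy-2-(methoxymethoxy)phenyl]ethan-1-one F2.
   - Heating with N,N-dimethylformamide dimethyl acetal at 90 °C should give (E)-1-[3,6-bis(benzyloxy)-4,5-dimethoxy-2-(methoxymethoxy)phenyl]-3-(dimethylamino)prop-2-en-1-one F3.
   - Aqueous HCl in MeOH at 50 °C removes the MOM group and closes the pyranone to 5,8-bis(benzyloxy)-6,7-dimethoxy-4H-chromen-4-one F4.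
   - Enantioselective conjugate addition of 3,4-dimethoxyphenylboronic acid then gives 19. Conditions: Pd(OCOCF3)2, t-BuPyOx in the enantiomeric form that delivers the 2S product, NH4PF6, H2O, 1,2-dichloroethane, 60 °C.

2. Step 11. The hydrogen-bonded C5 phenol, flanked by the C6 methoxy group, may alkylate incompletely. Forcing the conditions risks enolisation and retro-oxa-Michael opening, with racemisation at C2. The fallback removes the carbonyl for the duration of the alkylation, sets out from 20 and returns at 21.
   - NaBH4 in MeOH at 0 °C should give (2S)-8-(benzyloxy)-2-(3,4-dimethoxyphenyl)-6,7-dimethoxychromane-4,5-diol F5 as a mixture of C4 epimers.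
   - The now unchelated phenol is methylated with MeI and K2CO3 in acetone to (2S)-8-(benzyloxy)-2-(3,4-dimethoxyphenyl)-5,6,7-trimethoxychroman-4-ol F6.
   - Oxidation of the benzylic alcohol with Dess–Martin periodinane in CH2Cl2 (or MnO2) converges both epimers on 21.

3. Step 4. Exchange may occur at both bromines, arylmagnesium 6 may lose magnesium halide to an aryne before the borate is added, or exchange on the electron-rich ring may be slow. The fallback functionalises the two positions one after the other, sets out from 4 and returns at 8.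
   - NBS (1.0 equiv) in MeCN at 0 °C should give 1,4-bis(benzyloxy)-5-bromo-2,3-dimethoxybenzene F7.
   - n-BuLi in THF at −78 °C, then B(OMe)3, then AcOH/H2O2 should give 2,5-bis(benzyloxy)-3,4-dimethoxyphenol F8.
   - Ortho-bromination at the only free ring position (NBS, 1.0 equiv, catalytic i-Pr2NH, CH2Cl2, −78 to 0 °C) gives 8.

**Further compounds**
F1 | step 9 | 1,4-bis(benzyloxy)-2-bromo-5,6-dimethoxy-3-(methoxymethoxy)benzene | COCOc1c(Br)c(OCc2ccccc2)c(OC)c(OC)c1OCc1ccccc1
F2 | step 9 | 1-[3,6-bis(benzyloxy)-4,5-dimethoxy-2-(methoxymethoxy)phenyl]ethan-1-one | COCOc1c(C(C)=O)c(OCc2ccccc2)c(OC)c(OC)c1OCc1ccccc1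
F3 | step 9 | (E)-1-[3,6-bis(benzyloxy)-4,5-dimethoxy-2-(methoxymethoxy)phenyl]-3-(dimethylamino)prop-2-en-1-one | COCOc1c(C(=O)/C=C/N(C)C)c(OCc2ccccc2)c(OC)c(OC)c1OCc1ccccc1
F4 | step 9 | 5,8-bis(benzyloxy)-6,7-dimethoxy-4H-chromen-4-one | COc1c(OC)c(OCc2ccccc2)c2occc(=O)c2c1OCc1ccccc1
F5 | step 11 | (2S)-8-(benzyloxy)-2-(3,4-dimethoxyphenyl)-6,7-dimethoxychromane-4,5-diol (C4 epimers) | COc1ccc([C@@H]2CC(O)c3c(O)c(OC)c(OC)c(OCc4ccccc4)c3O2)cc1OC
F6 | step 11 | (2S)-8-(benzyloxy)-2-(3,4-dimethoxyphenyl)-5,6,7-trimethoxychroman-4-ol (C4 epimers) | COc1ccc([C@@H]2CC(O)c3c(OC)c(OC)c(OC)c(OCc4ccccc4)c3O2)cc1OC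
F7 | step 4 | 1,4-bis(benzyloxy)-5-bromo-2,3-dimethoxybenzene | COc1c(OC)c(OCc2ccccc2)c(Br)cc1OCc1ccccc1
F8 | step 4 | 2,5-bis(benzyloxy)-3,4-dimethoxyphenol | COc1c(OC)c(OCc2ccccc2)c(O)cc1OCc1ccccc1
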